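The 2H-pyran ring (chromene numbering) is disconnected at C3–C4 and O1–C8a into two three-atom units: oxirane 7, which carries O1, the quaternary stereocentre C2 and C3, and benzylic Grignard reagent 11, which carries C4, C4a and C8a of the hydroquinone ring. The key step is a one-pot formal [3+3] annulation: copper-catalysed attack of C4 on the epoxide CH2 (C3), then palladium-catalysed O-arylation of the liberated tertiary alkoxide at C8a. It exploits the 1,3-relationship of O1 and C3 across C2 and the ortho relationship of C4 and O1 on the benzene ring; C2, set earlier by asymmetric methylene transfer, is never touched. Dehydrogenation of C3–C4 and desilylation finish the chromenol.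

Key step: step 6

Remark: the binaphthoxide antipode in step 3 is the one that delivers methylene to the Re face of ketone 6; it is written as (S) by analogy with other methyl ketones, and the mirror-image catalyst is used should the sense of induction be the opposite.

Step 1
Reactants: 1 dihydro-β-ionone [4-(2,6,6-trimethylcyclohex-1-en-1-yl)butan-2-one]
Product: 3 2-(but-3-yn-1-yl)-1,3,3-trimethylcyclohex-1-ene, via enol phosphate 2 (not isolated)
Conditions: LiN(iPr)2 (1.05 equiv), THF, −78 °C; ClP(O)(OEt)2, −78 °C → rt; then LiN(iPr)2 (2.3 equiv), THF, −78 °C → rt; H2O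
Reagents that add atoms: none
Why: Kinetic deprotonation of the methyl ketone at the methyl group, O-phosphorylation and twofold amide-induced elimination of the enol phosphate (ketone-to-alkyne conversion via an enol phosphate) should give the terminal alkyne, the tetrasubstituted ring alkene being inert.

Step 2
Reactants: 3 2-(but-3-yn-1-yl)-1,3,3-trimethylcyclohex-1-ene; 4 methyl vinyl ketone
Product: 6 (5E)-6-methyl-8-(2,6,6-trimethylcyclohex-1-en-1-yl)oct-5-en-2-one, via alkenylalane 5 (not isolated)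
Conditions: Me3Al (2 equiv), Cp2ZrCl2 (25 mol %), ClCH2CH2Cl, rt; then THF, CuBr·SMe2 (10 mol %), 4, 0 °C → rt; aq. NH4Cl
Reagents that add atoms: trimethylaluminium C[Al](C)C
Why: Zirconium-catalysed syn-carboalumination (Negishi carboalumination) places methyl on the internal and aluminium on the terminal alkyne carbon, which fixes the E trisubstituted alkene, and copper-catalysed conjugate addition of the alkenylalane to the enone should transfer the alkenyl group with retention of geometry.

Step 3
Reactants: 6 (5E)-6-methyl-8-(2,6,6-trimethylcyclohex-1-en-1-yl)oct-5-en-2-one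
Product: 7 (2S)-2-methyl-2-[(3E)-4-methyl-6-(2,6,6-trimethylcyclohex-1-en-1-yl)hex-3-en-1-yl]oxirane
Conditions: Me3S(O)I, NaH, THF (ylide preformed); LaLi3[(S)-binaphthoxide]3 (5 mol %), [2,4,6-(MeO)3C6H2]3P=O (5 mol %), 5 Å molecular sieves, THF, rt
Reagents that add atoms: trimethylsulfoxonium iodide C[S+](C)(C)=O.[I-]
Why: Catalytic asymmetric Corey–Chaykovsky epoxidation, in which LaLi3[(S)-binaphthoxide]3 activates the ketone and directs the dimethylsulfoxonium methylide preformed from the sulfoxonium salt to the Re face (long chain versus methyl), so that betaine closure with loss of dimethyl sulfoxide sets C2 as S; the unactivated alkenes do not react with the ylide.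

Step 4
Reactants: 8 4-bromo-3-methylphenol
Product: 9 (4-bromo-3-methylphenoxy)tri(propan-2-yl)silane
Conditions: iPr3SiCl, imidazole, DMF, rt
Reagents that add atoms: chlorotri(propan-2-yl)silane CC(C)[Si](Cl)(C(C)C)C(C)C
Why: Imidazole-mediated O-silylation of the phenol; the bulky triisopropylsilyl ether is chosen because it should survive the Grignard, alkoxide and quinone conditions that follow.

Step 5
Reactants: 9 (4-bromo-3-methylphenoxy)tri(propan-2-yl)silane
Product: 10 [4-bromo-3-(bromomethyl)phenoxy]tri(propan-2-yl)silane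
Conditions: N-bromosuccinimide (1.05 equiv), AIBN (cat.), PhCF3, 85 °C
Reagents that add atoms: N-bromosuccinimide O=C1CCC(=O)N1Br
Why: Wohl–Ziegler radical bromination at the only benzylic position; the ring bromine and the silyl ether disfavour electrophilic ring bromination.

Step 6
Reactants: 10 [4-bromo-3-(bromomethyl)phenoxy]tri(propan-2-yl)silane; 7 (2S)-2-methyl-2-[(3E)-4-methyl-6-(2,6,6-trimethylcyclohex-1-en-1-yl)hex-3-en-1-yl]oxirane
Product: 13 {[(2S)-2-methyl-2-[(3E)-4-methyl-6-(2,6,6-trimethylcyclohex-1-en-1-yl)hex-3-en-1-yl]-3,4-dihydro-2H-chromen-6-yl]oxy}tri(propan-2-yl)silane, via benzylic Grignard reagent 11 (not isolated), via bromomagnesium alkoxide 12 (not isolated)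
Conditions: Mg, Et2O, 0 °C (slow addition of 10); then 7, CuI (10 mol %), THF, −30 → 0 °C; then t-BuOH, NaOtBu, Pd(OAc)2 (5 mol %), 2-(di-tert-butylphosphino)-1,1′-binaphthyl (6 mol %), toluene, 80 °C
Reagents that add atoms: none
Why: Magnesium inserts into the benzylic C–Br bond of 10 (not into the aryl C–Br bond) to give 11, whose CuI-catalysed SN2 attack on the unsubstituted oxirane carbon of 7 forms C3–C4 and liberates tertiary alkoxide 12; after exchange to the sodium alkoxide, oxidative addition of zerovalent palladium into the aryl C–Br bond, alkoxide coordination and C–O reductive elimination form O1–C8a. The closest known reaction types are the copper-catalysed Grignard opening of terminal epoxides and the intramolecular Buchwald–Hartwig etherification of aryl bromides with tertiary alcohols, here run in one flask as a formal [3+3] annulation. The dihydropyran ring closes in a 6-exo sense by reductive elimination from a seven-membered aryl palladium alkoxide. No new stereocentre is formed: C2 is delivered by 7, none of its four bonds is broken, and it stays S. The step needs regioselective opening at CH2, secured by the quaternary C2 and by copper catalysis at low temperature (which also suppresses Lewis-acid rearrangement of the epoxide), and clean C–O coupling, secured by the absence of beta-hydrogens on the tertiary alkoxide and by destroying surplus 11 with t-BuOH before palladium is added so that no Kumada coupling occurs.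

Step 7
Reactants: 13 {[(2S)-2-methyl-2-[(3E)-4-methyl-6-(2,6,6-trimethylcyclohex-1-en-1-yl)hex-3-en-1-yl]-3,4-dihydro-2H-chromen-6-yl]oxy}tri(propan-2-yl)silane
Product: 14 {[(2S)-2-methyl-2-[(3E)-4-methyl-6-(2,6,6-trimethylcyclohex-1-en-1-yl)hex-3-en-1-yl]-2H-chromen-6-yl]oxy}tri(propan-2-yl)silane
Conditions: DDQ (1.5 equiv), 1,4-dioxane, 80 °C, dark
Reagents that add atoms: none
Why: Quinone dehydrogenation, in which DDQ abstracts hydride from benzylic C4 (cation stabilised by the ortho ring oxygen O1) and loss of a C3 proton gives the 2H-chromene; C2 is quaternary, so further oxidation to a pyrylium ion is blocked and the stereocentre is untouched.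

Step 8
Reactants: 14 {[(2S)-2-methyl-2-[(3E)-4-methyl-6-(2,6,6-trimethylcyclohex-1-en-1-yl)hex-3-en-1-yl]-2H-chromen-6-yl]oxy}tri(propan-2-yl)silane
Product: 15 (2S)-2-methyl-2-[(3E)-4-methyl-6-(2,6,6-trimethylcyclohex-1-en-1-yl)hex-3-en-1-yl]-2H-chromen-6-ol
Conditions: Bu4NF, AcOH (1:1), THF, 0 °C, dark
Reagents that add atoms: none
Why: Fluoride-induced cleavage of the aryl silyl ether; acetic acid buffering, low temperature and exclusion of light should keep the chromenolate from electrocyclic ring opening, which would racemise C2.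

Compound list
1 | dihydro-β-ionone, 4-(2,6,6-trimethylcyclohex-1-en-1-yl)butan-2-one | CC(=O)CCC1=C(C)CCCC1(C)C | starting material
2 | diethyl 4-(2,6,6-trimethylcyclohex-1-en-1-yl)but-1-en-2-yl phosphate | C=C(CCC1=C(C)CCCC1(C)C)OP(=O)(OCC)OCC | intermediate
3 | 2-(but-3-yn-1-yl)-1,3,3-trimethylcyclohex-1-ene | C#CCCC1=C(C)CCCC1(C)C | intermediate
4 | methyl vinyl ketone, but-3-en-2-one | CC(=O)C=C | starting material
5 | dimethyl[(1E)-2-methyl-4-(2,6,6-trimethylcyclohex-1-en-1-yl)but-1-en-1-yl]alumane | C[Al](C)/C=C(\C)CCC1=C(C)CCCC1(C)C | intermediate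
6 | (5E)-6-methyl-8-(2,6,6-trimethylcyclohex-1-en-1-yl)oct-5-en-2-one | CC(=O)CC/C=C(\C)CCC1=C(C)CCCC1(C)C | intermediate
7 | (2S)-2-methyl-2-[(3E)-4-methyl-6-(2,6,6-trimethylcyclohex-1-en-1-yl)hex-3-en-1-yl]oxirane | C[C@]1(CC/C=C(\C)CCC2=C(C)CCCC2(C)C)CO1 | intermediate
8 | 4-bromo-3-methylphenol | Cc1cc(O)ccc1Br | starting material
9 | (4-bromo-3-methylphenoxy)tri(propan-2-yl)silane | Cc1cc(O[Si](C(C)C)(C(C)C)C(C)C)ccc1Br | intermediate
10 | [4-bromo-3-(bromomethyl)phenoxy]tri(propan-2-yl)silane | BrCc1cc(O[Si](C(C)C)(C(C)C)C(C)C)ccc1Br | intermediate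
11 | {2-bromo-5-[(triisopropylsilyl)oxy]benzyl}magnesium bromide | Br[Mg]Cc1cc(O[Si](C(C)C)(C(C)C)C(C)C)ccc1Br | intermediate
12 | bromomagnesium (3S,6E)-1-{2-bromo-5-[(triisopropylsilyl)oxy]phenyl}-3,7-dimethyl-9-(2,6,6-trimethylcyclohex-1-en-1-yl)non-6-en-3-olate | C[C@@](CCc1cc(O[Si](C(C)C)(C(C)C)C(C)C)ccc1Br)(CC/C=C(\C)CCC2=C(C)CCCC2(C)C)O[Mg]Br | intermediate
13 | {[(2S)-2-methyl-2-[(3E)-4-methyl-6-(2,6,6-trimethylcyclohex-1-en-1-yl)hex-3-en-1-yl]-3,4-dihydro-2H-chromen-6-yl]oxy}tri(propan-2-yl)silane | C[C@]1(CC/C=C(\C)CCC2=C(C)CCCC2(C)C)CCc3cc(O[Si](C(C)C)(C(C)C)C(C)C)ccc3O1 | intermediate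
14 | {[(2S)-2-methyl-2-[(3E)-4-methyl-6-(2,6,6-trimethylcyclohex-1-en-1-yl)hex-3-en-1-yl]-2H-chromen-6-yl]oxy}tri(propan-2-yl)silane | C[C@]1(CC/C=C(\C)CCC2=C(C)CCCC2(C)C)C=Cc3cc(O[Si](C(C)C)(C(C)C)C(C)C)ccc3O1 | intermediate
15 | (2S)-2-methyl-2-[(3E)-4-methyl-6-(2,6,6-trimethylcyclohex-1-en-1-yl)hex-3-en-1-yl]-2H-chromen-6-ol | C[C@]1(CC/C=C(\C)CCC2=C(C)CCCC2(C)C)C=Cc3cc(O)ccc3O1 | target

Total step count: 8. Longest linear sequence: 6 steps (steps 1, 2, 3, 6, 7, 8).

Steps most likely to fail

Step 6. Wurtz-type homocoupling during formation of the benzylic Grignard reagent, Lewis-acid-induced rearrangement of the epoxide before C–C bond formation, or inhibition of the palladium stage by the magnesium and copper salts of the crude mixture may erode the annulation. The fallback sets out from 10 and 7 and comes back at 13, and replaces the Grignard reagent by a sulfone-stabilised carbanion. Displacement of the benzylic bromide of 10 with PhSO2Na (DMF, rt) should give {4-bromo-3-[(phenylsulfonyl)methyl]phenoxy}tri(propan-2-yl)silane F1. Its lithium carbanion (LiN(SiMe3)2, THF/DMPU, 0 → 40 °C) should open 7 at the CH2 carbon to give the hydroxy sulfone (3S,6E)-1-{2-bromo-5-[(triisopropylsilyl)oxy]phenyl}-3,7-dimethyl-1-(phenylsulfonyl)-9-(2,6,6-trimethylcyclohex-1-en-1-yl)non-6-en-3-ol F2 (C1 epimers), which is purified. The same palladium-catalysed etherification (NaOtBu, Pd(OAc)2, 2-(di-tert-butylphosphino)-1,1′-binaphthyl, toluene, 80 °C) should close it to the 4-(phenylsulfonyl)chroman F3. Reductive desulfonylation (SmI2, THF/DMPU, MeOH, −78 °C) should then give 13.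

Step 2. Competing transfer of methyl instead of the alkenyl group from aluminium, and Lewis-acid-induced oligomerisation of methyl vinyl ketone, may lower the yield of 6. The fallback sets out from 3 (through alane 5) and comes back at 6. Alane 5 is quenched with I2 (THF, −30 °C) to give 2-[(3E)-4-iodo-3-methylbut-3-en-1-yl]-1,3,3-trimethylcyclohex-1-ene F4. Negishi coupling with CH2=CHCH2CH2ZnBr (Pd(PPh3)4, THF, rt) should give 1,3,3-trimethyl-2-[(3E)-3-methylocta-3,7-dien-1-yl]cyclohex-1-ene F5. Wacker oxidation of its only monosubstituted alkene (PdCl2, CuCl, O2, DMF/H2O) should give 6.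

Step 7. Hydride abstraction from the allylic positions of the side chain and of the tetrasubstituted ring alkene may compete with abstraction at C4, and the electron-rich chromene may be oxidised further. The fallback sets out from 7 and 10 and comes back at 14, and introduces C3=C4 at the alkene level before ring closure. Hydroxide opening of 7 at CH2 (KOH, DMSO/H2O, 90 °C) should give (2S,5E)-2,6-dimethyl-8-(2,6,6-trimethylcyclohex-1-en-1-yl)oct-5-ene-1,2-diol F6. Parikh–Doering oxidation (SO3·pyridine, DMSO, Et3N) should give (2S,5E)-2-hydroxy-2,6-dimethyl-8-(2,6,6-trimethylcyclohex-1-en-1-yl)oct-5-enal F7. Bromide 10 and PPh3 (toluene, 80 °C) should give {2-bromo-5-[(triisopropylsilyl)oxy]benzyl}triphenylphosphonium bromide F8. A salt-free Wittig reaction of the ylide from F8 (KN(SiMe3)2, 2 equiv of ylide, THF, −78 °C) with F7 should give mainly (3S,1Z,6E)-1-{2-bromo-5-[(triisopropylsilyl)oxy]phenyl}-3,7-dimethyl-9-(2,6,6-trimethylcyclohex-1-en-1-yl)nona-1,6-dien-3-ol F9. The palladium-catalysed etherification of step 6 should then close F9 directly to 14, since only the Z isomer can cyclise.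

Further compounds
F1 | step 6 | {4-bromo-3-[(phenylsulfonyl)methyl]phenoxy}tri(propan-2-yl)silane | O=S(=O)(Cc1cc(O[Si](C(C)C)(C(C)C)C(C)C)ccc1Br)c1ccccc1
F2 | step 6 | (3S,6E)-1-{2-bromo-5-[(triisopropylsilyl)oxy]phenyl}-3,7-dimethyl-1-(phenylsulfonyl)-9-(2,6,6-trimethylcyclohex-1-en-1-yl)non-6-en-3-ol | C[C@@](O)(CC(c1cc(O[Si](C(C)C)(C(C)C)C(C)C)ccc1Br)S(=O)(=O)c1ccccc1)CC/C=C(\C)CCC1=C(C)CCCC1(C)C
F3 | step 6 | {[(2S)-2-methyl-2-[(3E)-4-methyl-6-(2,6,6-trimethylcyclohex-1-en-1-yl)hex-3-en-1-yl]-4-(phenylsulfonyl)-3,4-dihydro-2H-chromen-6-yl]oxy}tri(propan-2-yl)silane | C[C@]1(CC/C=C(\C)CCC2=C(C)CCCC2(C)C)CC(S(=O)(=O)c2ccccc2)c2cc(O[Si](C(C)C)(C(C)C)C(C)C)ccc2O1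
F4 | step 2 | 2-[(3E)-4-iodo-3-methylbut-3-en-1-yl]-1,3,3-trimethylcyclohex-1-ene | I/C=C(\C)CCC1=C(C)CCCC1(C)C
F5 | step 2 | 1,3,3-trimethyl-2-[(3E)-3-methylocta-3,7-dien-1-yl]cyclohex-1-ene | C=CCC/C=C(\C)CCC1=C(C)CCCC1(C)C
F6 | step 7 | (2S,5E)-2,6-dimethyl-8-(2,6,6-trimethylcyclohex-1-en-1-yl)oct-5-ene-1,2-diol | C[C@@](O)(CO)CC/C=C(\C)CCC1=C(C)CCCC1(C)C
F7 | step 7 | (2S,5E)-2-hydroxy-2,6-dimethyl-8-(2,6,6-trimethylcyclohex-1-en-1-yl)oct-5-enal | C[C@@](O)(C=O)CC/C=C(\C)CCC1=C(C)CCCC1(C)C
F8 | step 7 | {2-bromo-5-[(triisopropylsilyl)oxy]benzyl}triphenylphosphonium bromide | Brc1ccc(O[Si](C(C)C)(C(C)C)C(C)C)cc1C[P+](c1ccccc1)(c1ccccc1)c1ccccc1.[Br-]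
F9 | step 7 | (3S,1Z,6E)-1-{2-bromo-5-[(triisopropylsilyl)oxy]phenyl}-3,7-dimethyl-9-(2,6,6-trimethylcyclohex-1-en-1-yl)nona-1,6-dien-3-ol | C[C@@](O)(/C=C\c1cc(O[Si](C(C)C)(C(C)C)C(C)C)ccc1Br)CC/C=C(\C)CCC1=C(C)CCCC1(C)C
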